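At late times target falls in both earlier runs, so each run passes a peak, and the flask is wanted at its own peak.

| setting | midnight | dawn | flask |
|---|---|---|---|
| substrate | 0.50 M | 0.75 M | 1.0 M |
| partner | 2.5 M | 2.5 M | 2.50 M |
| remark | run made earlier | run made earlier |  |
| time |  |  | 6.0 min |

- midnight (time / min: target / %): 0.667: 35.2; 1.00: 41.5; 1.33: 43.2; 2.00: 42.5; 3.00: 35.9; 4.00: 29.1; 6.00: 26.5
- dawn (time / min: target / %): 0.667: 38.4; 1.00: 46.4; 1.33: 51.9; 2.00: 55.3; 3.00: 54.4; 4.00: 50.7; 6.00: 43.6

(each reading ± 0.5 percentage points)

- a reading or a percentage of target counts all its forms, free or not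

- the best time, 6.0 min at the latest, for target
- the amount of target, in percent of the substrate charged, at that time

The reckoning goes by the shortfall, which is c(substrate) at the start minus target at the peak, in M. At the highest readings, 43.2 % in the midnight run and 55.3 % in the dawn run, the shortfall reads 0.284 M and 0.335 M. So the slope of the shortfall against the charge reads 0.205, less than the midnight share of 0.568, and the highest reading climbs from the midnight run to the dawn run. For the flask this gives a shortfall of 0.387 M, hence a peak of 61.3 %. The peak readings moved 0.670 min later between the runs, and one more such step gives 2.67 min.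

The forecast differs from this reckoning and is later, with 64 % at 3.2 min, on the ground “Substrate seems to hold back the destruction”.

The flask gives 64.1 % at 2.67 min.

    target ⇌ isomer of the product (K = 2.90, k = 0.0180 s⁻¹)
    partner + intermediate → target (k = 0.420 L mol⁻¹ s⁻¹)
    crystals ⇌ target, rate k3*(cs3 - [target]) while solid is left; crystals form when [target] > cs3 (solubility = 0.160 M, k = 0.360 s⁻¹)
    substrate → intermediate (k = 0.0180 s⁻¹)
    2 intermediate → homo product (k = 0.170 L mol⁻¹ s⁻¹)

The flask's shortfall is 0.359 M, smaller than the reckoned 0.387 M, and at the best time the isomer of the product holds 29.8 % of the substrate charged. A neighbour flask charged with 0.60 M of substrate, its partner as in the flask, has by the same slope a reckoned shortfall of 0.304 M, which makes a best of 49.3 %, and that flask gives 49.3 %.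

The readings are simulated for an exercise; the scatter is artificial.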